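## The problem

Target 17 is a flavone: a 4-pyranone (ring C) fused to a benzene ring A that carries no hydrogen at all, and joined at C2 to a symmetric 3,5-dihydroxy-4-methoxyphenyl ring B. It has no stereocentre, so the difficulty is purely constitutional. Seven oxygens sit on the two benzene rings, three as methyl ethers (C6, C8, C4') and four as free hydroxyls (C5, C7, C3', C5'), and the two kinds must be kept apart throughout. Ring A is pentaoxygenated with hydroxyl and methoxyl alternating, a pattern no cheap arene offers complete, so C–O bonds and the C4a–C4 bond must be made on a ring that becomes more hindered and more easily oxidised with each substituent. The free tetrahydroxyflavone is an electron-rich polyphenol that would not tolerate strong base in air, oxidants, or the Lewis acids that strip aryl methyl ethers; its hydroxyls therefore travel as benzyl ethers and are released last. The enabling feature is C4a: it lies between C5 and C8a, both oxygen-bearing, and ring A has a local mirror plane through C4a and C7. A nitrile oxide carbon attached there (the future C4) is flanked by two ortho substituents and persists as a monomer, and once C3–C4 is made either ortho oxygen closes ring C to the same flavone. C3 is an unsubstituted CH, so C2 and C3 can come from a terminal aryl alkyne.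

## Retrosynthesis

**17 back to 15.** The O1–C2 bond is cut and the C4 carbonyl is traced back to a C–N bond. This leads through the pentahydroxy β-amino enone 16 to the fully benzylated 3,5-diarylisoxazole 15, which is a masked 1,3-diketone. The neighbouring cuts (C2–C3 by Claisen-type acylation or chalcone condensation of a ring A methyl ketone) need strong base and a ring A in which one ortho oxygen is free and the other protected. Isoxazole 15 needs neither, because its N–O bond opens by hydrogenolysis, the same operation that removes the benzyl groups. The forward reaction must cleave N–O and five benzyl ethers without reducing the enaminone, and then close ring C in dilute acid.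

**15 back to 9 and 14.** The isoxazole is cut at the future C3–C4 bond and at its O–C5 bond (a temporary O–C2 bond), giving nitrile oxide 9 and terminal alkyne 14. This is the convergent cut: each half already carries all its oxygens in final form, and the halves meet under neutral conditions. A cut at C4–C4a would mean acylating a pentaalkoxybenzene at its last, most hindered position with a Lewis acid that attacks the ethers. The cycloaddition must give the 3,5-regioisomer and the dipole must not dimerise; the terminal alkyne and the two ortho benzyloxy groups of 9 take care of both.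

**9 back to 6.** The C≡N–O dipole is traced through hydroximoyl chloride 8 and oxime 7 to aldehyde 6, by oxime chlorination and dehydrochlorination. This is functional-group change on one carbon only. The forward steps must avoid nuclear chlorination, which ring A cannot undergo because it has no ring C–H left.

**6 back to 4.** The two ortho benzyl ethers are removed to give dihydroxy aldehyde 5, and the C1–CHO bond is then cut to give resorcinol 4. Formylating at the free-phenol stage uses the only ring C–H of 4, activated by two ortho hydroxyls and a para benzyloxy group, so regiochemistry is not in question. Formylating after benzylation would place the electrophile between two bulky ethers on a less activated ring.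

**4 back to 1.** The two C–OH bonds of 4 are cut to the C–Br bonds of dibromide 3, which comes from benzyl ether 2 and so from syringol 1. Syringol already has the OMe–O–OMe triad of C6, C7 and C8 with the central oxygen distinct from the methyls. The forward reactions are a regioselective dibromination para to each methoxy group and a double palladium-catalysed hydroxylation.

**14 back to 10.** The alkyne carbon is removed by reversing a one-carbon homologation of aldehyde 13. The aldehyde comes through alcohol 12 and dibenzyl ester 11 from methyl 3,5-dihydroxy-4-methoxybenzoate 10. Ester 10 already holds the ring B pattern with the 4-methoxyl in place, so only protection and oxidation-level adjustment are needed.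

## Roads not taken

**Alternative 1: anodic C–O closure onto ring A.** The cut is O1–C8a. The open-chain 1,3-diketone A1, whose ring A still has one C–H, would be oxidised at an anode so that the enol oxygen attacks that carbon and closes the pyranone, giving chromone A2 with loss of two electrons and two protons.
- Merits: ring A needs one oxygen fewer before the key step, no nitrogen has to be introduced and removed, the reagent is electricity, and only one ring C–H is available, so the site of closure is fixed.
- Weak points: the tetraalkoxy arene and the enol are both easily oxidised, so dealkylative quinone formation and oxidation at the benzylic ether positions compete with C–O closure. Ring B has to be deactivated as its bis-pivalate, which adds a deprotection. Closure of a flavone in this way has no direct precedent, so the key step would be a new method.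
- Comparison: this road is shorter in the ring A sequence, because the double hydroxylation of step 3 would not be needed. Against that, the chosen plan relies only on known reaction types, and its oxidations (oxime chlorination, MnO2) act on substrates that tolerate them.

**Alternative 2: one-carbon ring expansion of a benzofuran.** The cuts are C2–C3 and C3–C4. C3 would be inserted as dichlorocarbene A4 into the enol ether double bond of the 3-silyloxy-2-arylbenzofuran A3; the dichlorocyclopropane would open with loss of chloride and silyl to the 3-chloroflavone A5.
- Merits: a five-membered ring that closes easily is turned into the pyranone, and the chlorine at C3 could come off in the same hydrogenolysis that removes the benzyl groups, so the end game is no longer than the chosen one.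
- Weak points: A3 holds the same five ring A oxygens as 9 and also needs its C2–aryl bond made beforehand, so the two halves are joined early by a less reliable step and the route is less convergent. Carbene generation under strongly basic phase-transfer conditions threatens the silyl enol ether before cyclopropanation. The chlorine is of no use in this target. Ring expansion of this substrate class to chromones lacks close precedent.
- Comparison: the chosen plan joins the two rings in the key step itself and carries no atom that must be removed again other than the nitrogen, which leaves in the cyclisation.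

**Alternative 3: ring A by [3+3] annulation.** The cuts are C8–C8a and C5–C6. The enolate of 1,3-dimethoxyacetone A7 would displace methanethiolate from pyranone ester A6 and then acylate on the ester through its second α-carbon, building and aromatising ring A to give flavone A8 with free C5 and C7 hydroxyls.
- Merits: this is the most step-economical idea. No arene is functionalised, the alternating hydroxyl/methoxyl pattern arises directly, and ring A needs no protecting group.
- Weak points: A7 is a weakly acidic, doubly α-alkoxylated ketone that tends to self-condense. Its enolate can also attack the aryl-bearing carbon of the 4-pyranone and open the ring. After the first substitution the most acidic proton is the one on the newly attached carbon, not the one whose removal leads to ring closure. A6 itself has to be built in several steps.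
- Comparison: if the annulation worked it would beat the seven-step preparation of 9. The chosen plan accepts that length in exchange for a key step with close precedent and unambiguous regiochemistry.

Key step: step 12

Remark on the chemistry: nitrile oxide 9, flanked by two benzyloxy groups, is assumed to be isolable and storable cold for a short time, as 2,6-disubstituted aryl nitrile oxides generally are. The target has no stereocentre; the only descriptors in the route are the E oxime 7, the Z chloride 8 and the Z enaminone 16.

## Route

Step 1
Reactants: 1 2,6-dimethoxyphenol (syringol)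
Product: 2 2-(benzyloxy)-1,3-dimethoxybenzene
Conditions: BnBr, K2CO3, DMF, 60 °C
Reagents that add atoms: benzyl bromide, BrCc1ccccc1
Why: Williamson etherification of the phenoxide; the benzyl group marks the future C7 oxygen as a hydroxyl while the two methyl ethers remain as the C6 and C8 methoxyls.

Step 2
Reactants: 2 2-(benzyloxy)-1,3-dimethoxybenzene
Product: 3 3-(benzyloxy)-1,5-dibromo-2,4-dimethoxybenzene
Conditions: NBS (2.1 equiv), MeCN, 0 °C to rt, dark
Reagents that add atoms: N-bromosuccinimide, O=C1CCC(=O)N1Br
Why: Electrophilic aromatic bromination; each methoxy group activates the position para to itself and ortho to the other, whereas the central benzyloxy group is twisted out of conjugation and leaves C5 unreactive, the usual 4,6-pattern of 1,2,3-trialkoxybenzenes.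

Step 3
Reactants: 3 3-(benzyloxy)-1,5-dibromo-2,4-dimethoxybenzene
Product: 4 5-(benzyloxy)-4,6-dimethoxybenzene-1,3-diol
Conditions: Pd2(dba)3 (cat.), tBuXPhos (cat.), KOH, 1,4-dioxane/H2O, 100 °C, argon
Reagents that add atoms: potassium hydroxide, [K+].[OH-]
Why: Palladium-catalysed hydroxylation of aryl bromides (Buchwald-type C–O coupling with hydroxide); the bulky biaryl phosphine favours C–O reductive elimination over diaryl ether formation, and each bromide has only one ortho substituent.

Step 4
Reactants: 4 5-(benzyloxy)-4,6-dimethoxybenzene-1,3-diol
Product: 5 4-(benzyloxy)-2,6-dihydroxy-3,5-dimethoxybenzaldehyde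
Conditions: POCl3, DMF, MeCN, 0 °C to rt; then H2O, 50 °C
Reagents that add atoms: N,N-dimethylformamide, CN(C)C=O; water, O
Why: Vilsmeier–Haack formylation; the only ring C–H of 4 lies ortho to two hydroxyls and para to the benzyloxy group, so the chloroiminium ion has one possible site, and aqueous hydrolysis of the iminium salt (and of any aryl formate) should give the aldehyde.

Step 5
Reactants: 5 4-(benzyloxy)-2,6-dihydroxy-3,5-dimethoxybenzaldehyde
Product: 6 2,4,6-tris(benzyloxy)-3,5-dimethoxybenzaldehyde
Conditions: BnBr (2.5 equiv), K2CO3, DMF, 70 °C
Reagents that add atoms: benzyl bromide, BrCc1ccccc1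
Why: Williamson etherification; the hydrogen-bonded ortho hydroxyls of a salicylaldehyde alkylate with K2CO3 in warm DMF, and the aldehyde has no α-hydrogen to interfere.

Step 6
Reactants: 6 2,4,6-tris(benzyloxy)-3,5-dimethoxybenzaldehyde
Product: 7 (E)-2,4,6-tris(benzyloxy)-3,5-dimethoxybenzaldehyde oxime
Conditions: NH2OH·HCl, NaOAc, EtOH/H2O, 80 °C
Reagents that add atoms: hydroxylamine hydrochloride, NO.Cl
Why: Condensation of an aldehyde with hydroxylamine; di-ortho-substituted benzaldehydes still form oximes readily and the E isomer is the stable one.

Step 7
Reactants: 7 (E)-2,4,6-tris(benzyloxy)-3,5-dimethoxybenzaldehyde oxime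
Product: 9 2,4,6-tris(benzyloxy)-3,5-dimethoxybenzonitrile oxide, via hydroximoyl chloride 8 (not isolated)
Conditions: NCS, DMF, 0 °C to rt; then Et3N, CH2Cl2, 0 °C; cold aqueous wash, crystallisation
Reagents that add atoms: none
Why: Chlorination of the aldoxime at carbon and base-induced 1,3-elimination of HCl (Huisgen generation of a nitrile oxide); ring A has no free position for nuclear chlorination, and the two flanking benzyloxy groups block dimerisation so that 9 can be isolated like other 2,6-disubstituted aryl nitrile oxides.

Step 8
Reactants: 10 methyl 3,5-dihydroxy-4-methoxybenzoate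
Product: 11 methyl 3,5-bis(benzyloxy)-4-methoxybenzoate
Conditions: BnBr (2.4 equiv), K2CO3, DMF, 60 °C
Reagents that add atoms: benzyl bromide, BrCc1ccccc1
Why: Williamson etherification of both phenols; the methyl ester is stable to carbonate in DMF.

Step 9
Reactants: 11 methyl 3,5-bis(benzyloxy)-4-methoxybenzoate
Product: 12 [3,5-bis(benzyloxy)-4-methoxyphenyl]methanol
Conditions: LiAlH4, THF, 0 °C to rt; aqueous NaOH work-up
Reagents that add atoms: none
Why: Hydride reduction of an ester to the primary alcohol; benzyl and methyl aryl ethers are inert to LiAlH4.

Step 10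
Reactants: 12 [3,5-bis(benzyloxy)-4-methoxyphenyl]methanol
Product: 13 3,5-bis(benzyloxy)-4-methoxybenzaldehyde
Conditions: activated MnO2, CH2Cl2, rt
Reagents that add atoms: none
Why: Selective oxidation of a benzylic alcohol by MnO2, which stops at the aldehyde and leaves the ethers untouched.

Step 11
Reactants: 13 3,5-bis(benzyloxy)-4-methoxybenzaldehyde
Product: 14 1,3-bis(benzyloxy)-5-ethynyl-2-methoxybenzene
Conditions: dimethyl (1-diazo-2-oxopropyl)phosphonate, K2CO3, MeOH, rt
Reagents that add atoms: dimethyl (1-diazo-2-oxopropyl)phosphonate, CC(=O)C(=[N+]=[N-])P(=O)(OC)OC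
Why: Ohira–Bestmann (Seyferth–Gilbert) homologation; methanolysis frees the diazomethylphosphonate anion, which adds to the non-enolisable aldehyde, and loss of phosphate and N2 with a 1,2-hydride shift should give the terminal alkyne.

Step 12
Reactants: 9 2,4,6-tris(benzyloxy)-3,5-dimethoxybenzonitrile oxide, 14 1,3-bis(benzyloxy)-5-ethynyl-2-methoxybenzene
Product: 15 5-[3,5-bis(benzyloxy)-4-methoxyphenyl]-3-[2,4,6-tris(benzyloxy)-3,5-dimethoxyphenyl]-1,2-oxazole
Conditions: 14 (1.2 equiv), toluene, 80 °C, argon
Reagents that add atoms: none
Why: A concerted but asynchronous 1,3-dipolar cycloaddition ([3+2], four π electrons of the C–N–O dipole with two of the alkyne) joins the nitrile oxide carbon to the terminal alkyne carbon (the future C3–C4 bond) and the dipole oxygen to the internal alkyne carbon (the future C2). The closest known reaction is the Huisgen cycloaddition of isolable 2,6-disubstituted aryl nitrile oxides, such as mesitonitrile oxide, with terminal arylacetylenes. The isoxazole ring is closed intermolecularly, both ring bonds forming in one transition state, so no rule for chain cyclisation applies and the aromatic product forms directly. No stereocentre is created. The step needs 3,5- over 3,4-regiochemistry: the unsubstituted alkyne terminus is the sterically open carbon with the larger frontier-orbital coefficient, and the bulky di-ortho-benzyloxy aryl group disfavours ring B at the adjacent C4. It also needs the dipole to add and not dimerise, which the two ortho benzyloxy groups ensure. The temperature is kept at or below 80 °C so that thermal isomerisation of the hindered dipole does not compete.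

Step 13
Reactants: 15 5-[3,5-bis(benzyloxy)-4-methoxyphenyl]-3-[2,4,6-tris(benzyloxy)-3,5-dimethoxyphenyl]-1,2-oxazole
Product: 17 5,7-dihydroxy-2-(3,5-dihydroxy-4-methoxyphenyl)-6,8-dimethoxy-4H-chromen-4-one, via pentahydroxy amino enone 16 (not isolated)
Conditions: H2 (1 atm), 10% Pd/C, THF/MeOH, rt; filter under argon; then 2 M aq HCl, MeOH, 65 °C
Reagents that add atoms: water, O
Why: Heterogeneous hydrogenolysis cleaves the five benzyl ethers and the weak N–O bond of the isoxazole, the standard unmasking of an isoxazole to a β-amino enone. In aqueous acid an ortho hydroxyl of ring A adds to the ring B ketone (six-membered closure), water is lost and the C–N unit is hydrolysed, so the C4 oxygen comes from water and nitrogen leaves as NH4Cl. The symmetry of ring A makes the choice of ortho hydroxyl irrelevant.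

## Compound list

1 | 2,6-dimethoxyphenol (syringol) | COc1cccc(OC)c1O | starting material
2 | 2-(benzyloxy)-1,3-dimethoxybenzene | COc1cccc(OC)c1OCc1ccccc1 | intermediate
3 | 3-(benzyloxy)-1,5-dibromo-2,4-dimethoxybenzene | COc1c(Br)cc(Br)c(OC)c1OCc1ccccc1 | intermediate
4 | 5-(benzyloxy)-4,6-dimethoxybenzene-1,3-diol | COc1c(O)cc(O)c(OC)c1OCc1ccccc1 | intermediate
5 | 4-(benzyloxy)-2,6-dihydroxy-3,5-dimethoxybenzaldehyde | COc1c(O)c(C=O)c(O)c(OC)c1OCc1ccccc1 | intermediate
6 | 2,4,6-tris(benzyloxy)-3,5-dimethoxybenzaldehyde | COc1c(OCc2ccccc2)c(C=O)c(OCc2ccccc2)c(OC)c1OCc1ccccc1 | intermediate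
7 | (E)-2,4,6-tris(benzyloxy)-3,5-dimethoxybenzaldehyde oxime | COc1c(OCc2ccccc2)c(/C=N/O)c(OCc2ccccc2)c(OC)c1OCc1ccccc1 | intermediate
8 | (Z)-2,4,6-tris(benzyloxy)-N-hydroxy-3,5-dimethoxybenzenecarboximidoyl chloride (hydroximoyl chloride) | COc1c(OCc2ccccc2)c(/C(Cl)=N/O)c(OCc2ccccc2)c(OC)c1OCc1ccccc1 | intermediate (not isolated)
9 | 2,4,6-tris(benzyloxy)-3,5-dimethoxybenzonitrile oxide | [O-][N+]#Cc1c(OCc2ccccc2)c(OC)c(OCc2ccccc2)c(OC)c1OCc1ccccc1 | intermediate
10 | methyl 3,5-dihydroxy-4-methoxybenzoate | COC(=O)c1cc(O)c(OC)c(O)c1 | starting material
11 | methyl 3,5-bis(benzyloxy)-4-methoxybenzoate | COC(=O)c1cc(OCc2ccccc2)c(OC)c(OCc2ccccc2)c1 | intermediate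
12 | [3,5-bis(benzyloxy)-4-methoxyphenyl]methanol | COc1c(OCc2ccccc2)cc(CO)cc1OCc1ccccc1 | intermediate
13 | 3,5-bis(benzyloxy)-4-methoxybenzaldehyde | COc1c(OCc2ccccc2)cc(C=O)cc1OCc1ccccc1 | intermediate
14 | 1,3-bis(benzyloxy)-5-ethynyl-2-methoxybenzene | C#Cc1cc(OCc2ccccc2)c(OC)c(OCc2ccccc2)c1 | intermediate
15 | 5-[3,5-bis(benzyloxy)-4-methoxyphenyl]-3-[2,4,6-tris(benzyloxy)-3,5-dimethoxyphenyl]-1,2-oxazole | COc1c(OCc2ccccc2)cc(-c2cc(-c3c(OCc4ccccc4)c(OC)c(OCc4ccccc4)c(OC)c3OCc3ccccc3)no2)cc1OCc1ccccc1 | intermediate
16 | (Z)-3-amino-1-(3,5-dihydroxy-4-methoxyphenyl)-3-(2,4,6-trihydroxy-3,5-dimethoxyphenyl)prop-2-en-1-one | COc1c(O)cc(C(=O)/C=C(\N)c2c(O)c(OC)c(O)c(OC)c2O)cc1O | intermediate (not isolated)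
17 | 5,7-dihydroxy-2-(3,5-dihydroxy-4-methoxyphenyl)-6,8-dimethoxy-4H-chromen-4-one | COc1c(O)cc(-c2cc(=O)c3c(O)c(OC)c(O)c(OC)c3o2)cc1O | target

## Step count and risks

Total: 13 steps. Longest linear sequence: 9 steps (steps 1 to 7, 12 and 13). The ring B branch (steps 8 to 11) is 4 steps and joins at step 12.

**Step 12 (key step).** The cycloaddition may be too slow, because the dipole is both hindered and electron-rich, so that thermal isomerisation or slow decomposition of the nitrile oxide outruns it; a small loss of regiocontrol is the second concern. Fallback: a more reactive dipolarophile, setting out from 13 and 9 and returning at 15. Aldehyde 13 is methylenated (methyltriphenylphosphonium bromide, KOtBu, THF) to 1,3-bis(benzyloxy)-5-ethenyl-2-methoxybenzene F1. Styrenes add nitrile oxides faster than arylacetylenes and with the same orientation, so 9 and F1 should give the racemic 5-aryl-4,5-dihydro-1,2-oxazole F2. F2 is dehydrogenated with MnO2 in hot toluene to isoxazole 15.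

**Step 3.** The second C–O coupling may stall, the first-formed bromophenoxide may be arylated to a diaryl ether, hydrodebromination may intervene, and the electron-rich diol may oxidise during basic work-up. Fallback: C–B bond formation followed by oxidation, setting out from 3 and returning at 4. Double Miyaura borylation (B2pin2, Pd(dppf)Cl2, KOAc, dioxane, 90 °C) gives 2,2'-[5-(benzyloxy)-4,6-dimethoxy-1,3-phenylene]bis(4,4,5,5-tetramethyl-1,3,2-dioxaborolane) F3. Oxidation with H2O2/NaOH in THF at 0 °C then gives 4.

**Step 4.** Formylation between two hydroxyls may be slow for steric reasons, with O-formylation or phosphorylation of the phenols consuming the reagent. Fallback: install the formyl group as a nucleophile-derived carbon after protection, setting out from 4 and returning at 6 (5 is bypassed). Both hydroxyls are benzylated (BnBr, K2CO3, DMF) to 1,3,5-tris(benzyloxy)-2,4-dimethoxybenzene F4. The single ring C–H is brominated (NBS, MeCN) to 1,3,5-tris(benzyloxy)-2-bromo-4,6-dimethoxybenzene F5. Bromine–lithium exchange (n-BuLi, THF, −78 °C), which is faster than benzylic deprotonation, and a DMF quench then give 6.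

**Step 7.** Chlorination of the hindered oxime may be incomplete, and the dipole may be lost by isomerisation or hydrolysis during concentration and purification. Fallback: no halogenation and no isolation, setting out from 7 and 14 and returning at 15. Oxime 7 is oxidised with PhI(OAc)2 (MeOH, cat. TFA, rt) in the presence of alkyne 14, so that 9 is trapped as it forms; no new compound is made.

**Step 13.** Debenzylation may finish before the N–O bond of the diarylisoxazole is cut, or prolonged exposure may reduce the enaminone; the polyphenolic intermediates may also oxidise during the catalyst filtration. Fallback: separate the two events and avoid hydrogen, setting out from 15 and returning at 17. Mo(CO)6 in MeCN/H2O at 80 °C cleaves only the N–O bond, giving (Z)-3-amino-1-[3,5-bis(benzyloxy)-4-methoxyphenyl]-3-[2,4,6-tris(benzyloxy)-3,5-dimethoxyphenyl]prop-2-en-1-one F6. BCl3 with pentamethylbenzene (CH2Cl2, −78 °C) then removes the benzyl groups, and the aqueous HCl quench, warmed in MeOH, closes ring C to 17.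

## Further compounds

F1 | step 12 | 1,3-bis(benzyloxy)-5-ethenyl-2-methoxybenzene | C=Cc1cc(OCc2ccccc2)c(OC)c(OCc2ccccc2)c1
F2 | step 12 | 5-[3,5-bis(benzyloxy)-4-methoxyphenyl]-3-[2,4,6-tris(benzyloxy)-3,5-dimethoxyphenyl]-4,5-dihydro-1,2-oxazole (racemic) | COc1c(OCc2ccccc2)cc(C2CC(c3c(OCc4ccccc4)c(OC)c(OCc4ccccc4)c(OC)c3OCc3ccccc3)=NO2)cc1OCc1ccccc1
F3 | step 3 | 2,2'-[5-(benzyloxy)-4,6-dimethoxy-1,3-phenylene]bis(4,4,5,5-tetramethyl-1,3,2-dioxaborolane) | COc1c(B2OC(C)(C)C(C)(C)O2)cc(B2OC(C)(C)C(C)(C)O2)c(OC)c1OCc1ccccc1
F4 | step 4 | 1,3,5-tris(benzyloxy)-2,4-dimethoxybenzene | COc1c(OCc2ccccc2)cc(OCc2ccccc2)c(OC)c1OCc1ccccc1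
F5 | step 4 | 1,3,5-tris(benzyloxy)-2-bromo-4,6-dimethoxybenzene | COc1c(OCc2ccccc2)c(Br)c(OCc2ccccc2)c(OC)c1OCc1ccccc1
F0 | step 7 | none | none
F6 | step 13 | (Z)-3-amino-1-[3,5-bis(benzyloxy)-4-methoxyphenyl]-3-[2,4,6-tris(benzyloxy)-3,5-dimethoxyphenyl]prop-2-en-1-one | COc1c(OCc2ccccc2)cc(C(=O)/C=C(\N)c2c(OCc3ccccc3)c(OC)c(OCc3ccccc3)c(OC)c2OCc2ccccc2)cc1OCc1ccccc1
A1 | alternative 1 | 1-[2,4-bis(benzyloxy)-3,5-dimethoxyphenyl]-3-[4-methoxy-3,5-bis(pivaloyloxy)phenyl]propane-1,3-dione | COc1cc(C(=O)CC(=O)c2cc(OC(=O)C(C)(C)C)c(OC)c(OC(=O)C(C)(C)C)c2)c(OCc2ccccc2)c(OC)c1OCc1ccccc1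
A2 | alternative 1 | 5,7-bis(benzyloxy)-6,8-dimethoxy-2-[4-methoxy-3,5-bis(pivaloyloxy)phenyl]-4H-chromen-4-one | COc1c(OC(=O)C(C)(C)C)cc(-c2cc(=O)c3c(OCc4ccccc4)c(OC)c(OCc4ccccc4)c(OC)c3o2)cc1OC(=O)C(C)(C)C
A3 | alternative 2 | tert-butyl({4,6-bis(benzyloxy)-2-[3,5-bis(benzyloxy)-4-methoxyphenyl]-5,7-dimethoxy-1-benzofuran-3-yl}oxy)dimethylsilane | COc1c(OCc2ccccc2)cc(-c2oc3c(OC)c(OCc4ccccc4)c(OC)c(OCc4ccccc4)c3c2O[Si](C)(C)C(C)(C)C)cc1OCc1ccccc1
A4 | alternative 2 | dichlorocarbene | Cl[C]Cl
A5 | alternative 2 | 5,7-bis(benzyloxy)-2-[3,5-bis(benzyloxy)-4-methoxyphenyl]-3-chloro-6,8-dimethoxy-4H-chromen-4-one | COc1c(OCc2ccccc2)cc(-c2oc3c(OC)c(OCc4ccccc4)c(OC)c(OCc4ccccc4)c3c(=O)c2Cl)cc1OCc1ccccc1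
A6 | alternative 3 | methyl 6-[3,5-bis(benzyloxy)-4-methoxyphenyl]-2-(methylsulfanyl)-4-oxo-4H-pyran-3-carboxylate | COC(=O)c1c(SC)oc(-c2cc(OCc3ccccc3)c(OC)c(OCc3ccccc3)c2)cc1=O
A7 | alternative 3 | 1,3-dimethoxypropan-2-one (1,3-dimethoxyacetone) | COCC(=O)COC
A8 | alternative 3 | 2-[3,5-bis(benzyloxy)-4-methoxyphenyl]-5,7-dihydroxy-6,8-dimethoxy-4H-chromen-4-one | COc1c(OCc2ccccc2)cc(-c2cc(=O)c3c(O)c(OC)c(O)c(OC)c3o2)cc1OCc1ccccc1
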